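## The problem

- Target 42 is two tetra-ortho-substituted benzophenones joined by one CH2 group between rings B and C. It has no stereocentre, so nothing needs control in space, and every stereocentre that appears in an intermediate is transient and racemic.
- Rings B and C carry the same sequence of substituents (CH2, OMe, H, OH, aroyl, OH). They differ only in the aroyl group: ring A has a 2-hydroxyl where ring D has a 2-methoxyl. A formaldehyde-type union of two monomers would therefore have to be cross-selective between two nearly identical phloroglucinol rings.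
- The central difficulty is regiochemical. On ring C the bridge (C-1), OMe (C-2), OH (C-4), the ring D aroyl group (C-5) and OH (C-6) must be placed without relying on electrophilic substitution of a phloroglucinol ether, which does not distinguish the open positions.
- Each ketone carbon is flanked by two ortho substituents on both sides. Such ketones are best made by adding an aryl-metal to an aldehyde and oxidising the carbinol.
- Several features limit the conditions. The free polyphenol is air-sensitive and its diarylmethane link is acid-labile. The 2-methoxyl of ring D sits next to a carbonyl and is cleaved by strong Lewis acids. 2-Hydroxy-2'-alkoxybenzophenones close to xanthones under base and heat. The seven phenols are therefore released last, under neutral conditions.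
- The feature that permits the key step is the alternating oxygenation of ring C. Read around the ring, C-6 (OH), C-1 (CH2), C-2 (OMe) and C-3 (H) map onto C-1 (carbonyl), C-4, C-3 and C-2 of a 4-substituted 3-methoxycyclobutenone. C-4 (O) and C-5 map onto the two carbons of a silyl ynol ether.

## Retrosynthesis

**Deprotection (42 from 41 from 40).** The last cuts are five O–benzyl bonds and one O–Si bond. Benzyl ethers on rings A, B and D come off together by hydrogenolysis, which leaves methyl ethers, the hindered ketones and the diarylmethane alone. The triisopropylsilyl group on O-4 of ring C is removed just before with buffered fluoride. Acid- or Lewis-acid-labile groups were avoided for the late stages because of the bridge and the ring D methoxyl.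

**Ring D ketone (40 from 39, from aldehyde 32 and aryl iodide 37).** The bond cut is the one between the ketone carbon and ring D. An O-acylation and Fries shift was weighed for the neighbouring bond (ketone carbon to C-5). It was set aside because a Lewis acid would endanger five benzyl ethers, the silyl ether and the ring D methoxyl, and because C-3, para to the free hydroxyl, is also open. Addition of arylmagnesium reagent 38 (from 37) to salicylaldehyde 32 and oxidation of carbinol 39 is the standard answer for a tetra-ortho-substituted benzophenone. The forward reaction must leave the ring A/B ketone untouched, which its four ortho substituents secure.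

**Formyl group (32 from 30).** The bond from C-5 to the formyl carbon is cut. In phenol 30 only C-5 is both ortho to the one free hydroxyl and unsubstituted. A magnesium-phenoxide-mediated formylation reacts only at that ortho position, so the ring D carbon is placed without competition from C-3.

**Ring C (30 from cyclobutenone 21 and silyl ynol ether 25).** This is the key disconnection. The ring bonds C-5–C-6 and C-3–C-4 are cut, and the C-6–C-1 bond is broken and re-formed in the forward direction. It is preferred to a formaldehyde coupling of two monomers or a benzylation of a preformed ring C, because it builds ring C directly on the bridge carbon and delivers the three oxygens already differentiated: free OH at C-6, silyl ether at C-4, methyl ether at C-2. The precursors are a cyclobutenone that holds the complete ring A/B monomer and a two-carbon alkyne. The forward reaction needs only one selectivity, the orientation of the ketene–alkyne union.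

**Cyclobutenone (21 from acid 15 and methoxyacetylene 18).** Two bonds of the four-membered ring are cut. This returns ketene 20, made from acid chloride 19, and the ynol ether 18, which is made from chloroacetal 16. The same polarity rule as in the key step puts OMe at C-3 and the benzyl group at C-4. Silyl ynol ether 25 comes from acetylene 22 by oxidation of its lithium salt and O-silylation.

**Side chain (15 from 13 from 11 from 10 from 9 from 8).** The three-carbon chain is traced back to an allyl group: the acid to alcohol 13, then to alkene 11, whose ring-to-allyl bond comes from a Claisen rearrangement of allyl ether 9. In resorcinol 8 the two hydroxyls are equivalent, and so are C-3 and C-5 of its ring B. Mono-allylation and rearrangement can therefore give only one C-allyl compound (10). This avoids any contest between rings A and B, since ring A has no free hydroxyl.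

**Ring A/B ketone (8 from 7 from 6, from bis-MOM ether 4 and aldehyde 2).** The bond from the carbinol carbon to ring B is cut. The two methoxymethyl ethers of 4 direct lithiation to the carbon between them, which fixes the ketone para to the methoxyl. This was chosen over acylation of 5-methoxyresorcinol 3, which gives mixtures and xanthones. Aldehyde 2 is the dibenzyl ether of commercial 1, and 4 is the bis-acetal of 3.

**Ring D iodide (37 from 36 from 35 from 34 from methyl orsellinate 33).** The hydrogen bond of 33 allows the 4-hydroxyl to be benzylated first and the 2-hydroxyl methylated second. After saponification the carboxyl carbon, which already stands at the right ring position, is exchanged for iodine.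

## Roads not taken

**Alternative 1:** The cut falls on ring D. The bond from the ketone carbon to ring D and the bond from ring D to its future methyl carbon are made together. The aryne released from silylaryl triflate A2 with CsF inserts into the C–C bond of β-ketoester A3 and gives benzophenone A1. Ester cleavage and decarboxylation would then give the protected ring C/D monomer.
- Merits: the hindered ketone forms in one fluoride-mediated step at room temperature, without organolithium reagents or an oxidation. The methoxy group of the aryne steers the acyl group to the carbon next to it. For the ketone alone this is shorter and milder than steps 15, 20 and 21.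
- Weak points: A2 needs its own regiodefined multi-step preparation. Turning the arylacetic ester into a methyl group requires protodecarboxylation of an electron-rich arylacetic acid. Decisively, ring C in A1 is the symmetric 2,6-bis(benzyloxy)-4-methoxyphenyl group without the bridge. Joining it to the ring A/B half would fall back on a formaldehyde condensation between two nearly identical rings.
- Comparison: the chosen plan is longer, but it fixes the bridge and the oxygen pattern of ring C in one regiodefined step.

**Alternative 2:** The ring C to ketone bond is made intramolecularly. In acid A5 the future methyl carbon of ring D is tied as a benzylic ether to the ring C phenol oxygen. Trifluoroacetic anhydride closes the seven-membered ketone A4, and the final hydrogenolysis cuts the benzylic C–O bond to reveal the methyl group and the phenol together.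
- Merits: the tether can reach only C-5. No Lewis acid and no late organometallic reagent are needed, and one hydrogenolysis finishes the synthesis. For attaching ring D this is more economical than the formylation, Grignard addition and oxidation chosen here, and it needs no ring D iodide.
- Weak points: A5 presupposes a diarylmethane whose ring C has one free and one protected hydroxyl, which is exactly what the benzannulation provides; the alternative does not supply it. The benzylic bromide of the ring D ester must be made by radical bromination next to a benzyl ether and on an electron-rich ring. The flatter, conjugated oxepinone ketone of A4 is more exposed to over-reduction than an open, twisted benzophenone.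
- Comparison: it competes with steps 15 and 19 to 21, not with the key step, and could be grafted onto phenol 30. The chosen end game uses only standard operations and a ring D unit made without radical chemistry.

**Alternative 3:** The cut goes through ring A. Diketone A7 adds through its central carbon to ethyl crotonate A8, and its methyl group then condenses on the ester under NaOEt. This gives cyclohexanedione A6, which must be dehydrogenated to the resorcinol ring.
- Merits: cheap reagents, no organometallics, the hindered aryl–carbonyl bond is present from the start, and the methyl position is fixed by the crotonate. On paper this costs less than steps 1 to 4.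
- Weak points: the aromatic ring A aldehyde 1 is commercial, so building ring A is unnecessary. Triketone A6 is open to retro-Claisen cleavage by ethoxide. Aromatisation needs an oxidant in the presence of an electron-rich phloroglucinol ether and benzyl ethers. The route says nothing about the bridge or about ring C. For ring D the chelated 2-hydroxyl would have to be methylated in preference to the 4-hydroxyl.
- Comparison: the chosen plan uses a stoichiometric organolithium and an oxidation, but gets regiochemical certainty from the two directing acetal groups.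

Key step: step 14

Assumption: the target is taken as achiral (no stereocentre, free rotation about the aryl–carbonyl bonds at room temperature), so the transient stereocentres in 6, 21, 27, 29 and 39 are carried as racemates.

Abbreviation: ArB is the 2,4-bis(benzyloxy)-3-[2,4-bis(benzyloxy)-6-methylbenzoyl]-6-methoxyphenyl group (ring B carrying ring A), attached through its C-1. TIPS is triisopropylsilyl and MOM is methoxymethyl.

## Route

Step 1
Reactants: 1 2,4-dihydroxy-6-methylbenzaldehyde
Product: 2 2,4-bis(benzyloxy)-6-methylbenzaldehyde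
Conditions: BnBr (2.4 equiv), K2CO3, DMF, 60 °C
Reagents that add atoms: benzyl bromide, BrCc1ccccc1
Why: Williamson etherification; the chelated 2-hydroxyl needs DMF and warming, but both phenols should alkylate and the aldehyde is untouched.

Step 2
Reactants: 3 5-methoxyresorcinol
Product: 4 1-methoxy-3,5-bis(methoxymethoxy)benzene
Conditions: NaH, MOMCl, DMF, 0 °C to rt
Reagents that add atoms: chloromethyl methyl ether, COCCl
Why: O-alkylation of both phenoxides; the two acetal ethers later direct the metalation.

Step 3
Reactants: 4 1-methoxy-3,5-bis(methoxymethoxy)benzene; 2 2,4-bis(benzyloxy)-6-methylbenzaldehyde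
Product: 6 [2,4-bis(benzyloxy)-6-methylphenyl][4-methoxy-2,6-bis(methoxymethoxy)phenyl]methanol (racemic), via aryllithium 5 (not isolated)
Conditions: n-BuLi, THF, 0 °C; then 2, −78 °C to rt; H2O
Reagents that add atoms: none
Why: Directed ortho-metalation at the carbon between the two coordinating MOM ethers, then 1,2-addition to the non-enolisable aldehyde; the carbinol centre forms racemic and is erased in step 4.

Step 4
Reactants: 6 [2,4-bis(benzyloxy)-6-methylphenyl][4-methoxy-2,6-bis(methoxymethoxy)phenyl]methanol
Product: 7 [2,4-bis(benzyloxy)-6-methylphenyl][4-methoxy-2,6-bis(methoxymethoxy)phenyl]methanone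
Conditions: Dess–Martin periodinane, pyridine, CH2Cl2, rt
Reagents that add atoms: none
Why: Dess–Martin oxidation of a doubly benzylic alcohol; buffered, non-acidic conditions should avoid ionisation of the electron-rich benzhydrol and spare the MOM and benzyl ethers.

Step 5
Reactants: 7 [2,4-bis(benzyloxy)-6-methylphenyl][4-methoxy-2,6-bis(methoxymethoxy)phenyl]methanone
Product: 8 [2,4-bis(benzyloxy)-6-methylphenyl](2,6-dihydroxy-4-methoxyphenyl)methanone
Conditions: HCl (aq., cat.), MeOH, 50 °C
Reagents that add atoms: none
Why: Acid-catalysed acetal exchange with methanol removes both MOM groups; benzyl ethers and the ketone are stable, and the product has equivalent hydroxyls and equivalent C-3 and C-5 on ring B.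

Step 6
Reactants: 8 [2,4-bis(benzyloxy)-6-methylphenyl](2,6-dihydroxy-4-methoxyphenyl)methanone
Product: 9 [2-(allyloxy)-6-hydroxy-4-methoxyphenyl][2,4-bis(benzyloxy)-6-methylphenyl]methanone
Conditions: allyl bromide (1.1 equiv), K2CO3, acetone, reflux
Reagents that add atoms: allyl bromide, C=CCBr
Why: Williamson mono-alkylation; after the first alkylation the remaining hydroxyl is held in a stronger hydrogen bond to the carbonyl, which should slow the second.

Step 7
Reactants: 9 [2-(allyloxy)-6-hydroxy-4-methoxyphenyl][2,4-bis(benzyloxy)-6-methylphenyl]methanone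
Product: 10 (3-allyl-2,6-dihydroxy-4-methoxyphenyl)[2,4-bis(benzyloxy)-6-methylphenyl]methanone
Conditions: N,N-diethylaniline, 190 °C, sealed tube
Reagents that add atoms: none
Why: Aromatic Claisen rearrangement; the only free ortho carbon is C-3, and because C-3 and C-5 of the resulting resorcinol are equivalent only one C-allyl product can form.

Step 8
Reactants: 10 (3-allyl-2,6-dihydroxy-4-methoxyphenyl)[2,4-bis(benzyloxy)-6-methylphenyl]methanone
Product: 11 [3-allyl-2,6-bis(benzyloxy)-4-methoxyphenyl][2,4-bis(benzyloxy)-6-methylphenyl]methanone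
Conditions: BnBr, K2CO3, Bu4NI (cat.), DMF, 70 °C
Reagents that add atoms: benzyl bromide, BrCc1ccccc1
Why: Williamson etherification of both phenols; iodide catalysis and heat should overcome the hindrance of the hydroxyl between the allyl and aroyl groups.

Step 9
Reactants: 11 [3-allyl-2,6-bis(benzyloxy)-4-methoxyphenyl][2,4-bis(benzyloxy)-6-methylphenyl]methanone
Product: 13 [2,6-bis(benzyloxy)-3-(3-hydroxypropyl)-4-methoxyphenyl][2,4-bis(benzyloxy)-6-methylphenyl]methanone, via alkylborane 12 (not isolated)
Conditions: 9-BBN, THF, 0 °C to rt; then NaOH (aq.), H2O2, 0 °C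
Reagents that add atoms: hydrogen peroxide, OO
Why: Anti-Markovnikov hydroboration–oxidation of the terminal alkene; the tetra-ortho-substituted diaryl ketone is too hindered to be reduced by the bulky borane.

Step 10
Reactants: 13 [2,6-bis(benzyloxy)-3-(3-hydroxypropyl)-4-methoxyphenyl][2,4-bis(benzyloxy)-6-methylphenyl]methanone
Product: 15 3-(ArB)propanoic acid, via aldehyde 14 (not isolated)
Conditions: TEMPO (cat.), PhI(OAc)2, MeCN/H2O, rt
Reagents that add atoms: water, O
Why: Nitroxyl-catalysed oxidation of the primary alcohol through the aldehyde hydrate to the acid; metal-free and mild enough for benzyl ethers and the alkoxy-substituted rings.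

Step 11
Reactants: 16 2-chloro-1,1-dimethoxyethane
Product: 18 methoxyethyne (methoxyacetylene), via sodium methoxyacetylide 17 (not isolated)
Conditions: NaNH2 (3 equiv), liquid NH3, −33 °C; then cold brine, −20 °C; distillation into a cold trap
Reagents that add atoms: none
Why: Twofold base-induced elimination (HCl and methanol) from the α-chloro acetal gives the acetylide, and protonation releases the volatile ynol ether; this is the classical preparation of alkoxyacetylenes.

Step 12
Reactants: 15 3-(ArB)propanoic acid; 18 methoxyethyne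
Product: 21 4-[(ArB)methyl]-3-methoxycyclobut-2-en-1-one (racemic), via acid chloride 19 (not isolated), via ketene 20 (not isolated)
Conditions: (COCl)2, DMF (cat.), CH2Cl2, 0 °C to rt, evaporate; then 18 (4 equiv), Et3N, CH2Cl2, 0 °C to rt, closed vessel
Reagents that add atoms: none
Why: Dehydrochlorination gives the monoalkylketene, which undergoes (2+2) cycloaddition with the ynol ether (its CH carbon to the ketene carbonyl carbon) to the 3-alkoxycyclobutenone; C-4 forms racemic and is lost in step 14.

Step 13
Reactants: 22 acetylene
Product: 25 (ethynyloxy)tri(propan-2-yl)silane ((triisopropylsilyloxy)acetylene), via lithium acetylide 23 (not isolated), via lithium ethynolate 24 (not isolated)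
Conditions: n-BuLi, THF, −78 °C; LiOOt-Bu (from t-BuOOH and LiN(SiMe3)2), −78 to −20 °C; i-Pr3SiOTf, −78 to 0 °C
Reagents that add atoms: tert-butyl hydroperoxide, CC(C)(C)OO; triisopropylsilyl trifluoromethanesulfonate, CC(C)[Si](OS(=O)(=O)C(F)(F)F)(C(C)C)C(C)C
Why: Oxidation of a lithium acetylide by lithium tert-butyl peroxide gives the ynolate, and the bulky silyl triflate traps it on oxygen; this is the known route from terminal alkynes to triisopropylsilyl ynol ethers, applied to the parent alkyne.

Step 14
Reactants: 21 4-[(ArB)methyl]-3-methoxycyclobut-2-en-1-one; 25 (ethynyloxy)tri(propan-2-yl)silane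
Product: 30 2-[(ArB)methyl]-3-methoxy-5-[(triisopropylsilyl)oxy]phenol, via vinylketene 26 (not isolated), via vinylcyclobutenone 27 (not isolated), via dienylketene 28 (not isolated), via cyclohexadienone 29 (not isolated)
Conditions: 25 (3 equiv), toluene, 80 °C then 110 °C, sealed tube, argon
Reagents that add atoms: none
Why: Heating should open 21 by four-electron conrotatory electrocyclic ring opening (C-1–C-4 bond, the benzyl-bearing carbon turning outward) to methoxy vinylketene 26. The ketene C=C adds silyl ynol ether 25 in a (2+2) cycloaddition in which the nucleophilic CH carbon of 25 bonds to the ketene carbonyl carbon and the oxygen-bearing carbon to the ketene α-carbon, giving 27. A second four-electron opening of 27 (reversible, so the isomer with the alkenyl group turned inward is drained) gives dienylketene 28; six-electron disrotatory electrocyclisation then closes the six-membered ring C between the ketene carbon and the benzyl-bearing carbon to dienone 29, which tautomerises to phenol 30. The closest known reaction type is the thermal Danheiser benzannulation of cyclobutenones with trialkylsilyloxyalkynes, which gives resorcinol monosilyl ethers; the 3-methoxy group here supplies the third oxygen. No stereocentre survives, since C-4 of 21 and the sp3 ring carbons of 27 and 29 become sp2. The one selectivity needed is the orientation of the ketene–alkyne union; it is secured by the enol-ether polarisation of 25 against the electrophilic ketene carbon and places OH and OMe ortho and the silyl ether para to the bridge carbon. An excess of 25 should keep the vinylketene from being intercepted by the phenol as it forms.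

Step 15
Reactants: 30 2-[(ArB)methyl]-3-methoxy-5-[(triisopropylsilyl)oxy]phenol
Product: 32 3-[(ArB)methyl]-2-hydroxy-4-methoxy-6-[(triisopropylsilyl)oxy]benzaldehyde, via hydroxymethylphenol 31 (not isolated)
Conditions: MgCl2, Et3N, (CH2O)n, THF, reflux; dilute HCl work-up
Reagents that add atoms: formaldehyde (as paraformaldehyde), C=O
Why: Casnati–Skattebøl ortho-formylation: the magnesium phenoxide delivers formaldehyde to the ortho carbon through a chelate and a second formaldehyde oxidises the benzylic alkoxide by hydride transfer; only C-5 of ring C is ortho to the free phenol and open, para attack does not occur by this mechanism, and rings A, B have no free phenol.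

Step 16
Reactants: 33 methyl 2,4-dihydroxy-6-methylbenzoate (methyl orsellinate)
Product: 34 methyl 4-(benzyloxy)-2-hydroxy-6-methylbenzoate
Conditions: BnBr (1.05 equiv), K2CO3, acetone, reflux
Reagents that add atoms: benzyl bromide, BrCc1ccccc1
Why: Selective Williamson etherification; the 2-hydroxyl is hydrogen-bonded to the ester, so the 4-hydroxyl should react first.

Step 17
Reactants: 34 methyl 4-(benzyloxy)-2-hydroxy-6-methylbenzoate
Product: 35 methyl 4-(benzyloxy)-2-methoxy-6-methylbenzoate
Conditions: MeI, K2CO3, DMF, 50 °C
Reagents that add atoms: iodomethane, CI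
Why: O-methylation of the chelated phenol under more forcing conditions fixes the methoxyl that distinguishes ring D from ring A.

Step 18
Reactants: 35 methyl 4-(benzyloxy)-2-methoxy-6-methylbenzoate
Product: 36 4-(benzyloxy)-2-methoxy-6-methylbenzoic acid
Conditions: KOH, DMSO/H2O, 90 °C; then HCl (aq.), 0 °C
Reagents that add atoms: none
Why: Saponification of a di-ortho-substituted benzoate needs hot hydroxide in a dipolar solvent; cold acidification avoids protodecarboxylation of the electron-rich acid.

Step 19
Reactants: 36 4-(benzyloxy)-2-methoxy-6-methylbenzoic acid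
Product: 37 5-(benzyloxy)-2-iodo-1-methoxy-3-methylbenzene
Conditions: I2, K3PO4, MeCN, 100 °C, sealed tube
Reagents that add atoms: iodine, II
Why: Transition-metal-free decarboxylative ipso-iodination, known for electron-rich ortho-alkoxybenzoic acids; the carboxyl carbon is ortho to OMe and para to OBn, so ipso attack with loss of CO2 should be favoured.

Step 20
Reactants: 37 5-(benzyloxy)-2-iodo-1-methoxy-3-methylbenzene; 32 3-[(ArB)methyl]-2-hydroxy-4-methoxy-6-[(triisopropylsilyl)oxy]benzaldehyde
Product: 39 2-{[4-(benzyloxy)-2-methoxy-6-methylphenyl](hydroxy)methyl}-6-[(ArB)methyl]-5-methoxy-3-[(triisopropylsilyl)oxy]phenol (racemic), via arylmagnesium chloride 38 (not isolated)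
Conditions: 37 (2.5 equiv), i-PrMgCl·LiCl, THF, 0 °C to rt; then 32, 0 °C to rt; NH4Cl (aq.)
Reagents that add atoms: none
Why: Iodine–magnesium exchange, then Grignard 1,2-addition to the chelated magnesium salicylaldehyde (one equivalent is spent on the phenol); the ring A/B ketone with four ortho substituents should not be attacked, and the new carbinol centre is racemic and erased in step 21.

Step 21
Reactants: 39 2-{[4-(benzyloxy)-2-methoxy-6-methylphenyl](hydroxy)methyl}-6-[(ArB)methyl]-5-methoxy-3-[(triisopropylsilyl)oxy]phenol
Product: 40 [4-(benzyloxy)-2-methoxy-6-methylphenyl]{3-[(ArB)methyl]-2-hydroxy-4-methoxy-6-[(triisopropylsilyl)oxy]phenyl}methanone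
Conditions: MnO2 (activated, excess), CH2Cl2, rt
Reagents that add atoms: none
Why: Heterogeneous, neutral MnO2 oxidation of an activated benzylic alcohol; no acid is present to ionise the ortho-hydroxybenzhydrol, and the product is stabilised by its hydrogen bond.

Step 22
Reactants: 40 [4-(benzyloxy)-2-methoxy-6-methylphenyl]{3-[(ArB)methyl]-2-hydroxy-4-methoxy-6-[(triisopropylsilyl)oxy]phenyl}methanone
Product: 41 [4-(benzyloxy)-2-methoxy-6-methylphenyl]{3-[(ArB)methyl]-2,6-dihydroxy-4-methoxyphenyl}methanone
Conditions: Bu4NF, AcOH, THF, 0 °C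
Reagents that add atoms: none
Why: Fluoride cleavage of the aryl silyl ether; acetic acid buffering should prevent base-induced xanthone closure or oxidation of the phenoxide.

Step 23
Reactants: 41 [4-(benzyloxy)-2-methoxy-6-methylphenyl]{3-[(ArB)methyl]-2,6-dihydroxy-4-methoxyphenyl}methanone
Product: 42 (2,4-dihydroxy-6-methylphenyl)(2,6-dihydroxy-3-{[2,4-dihydroxy-3-(4-hydroxy-2-methoxy-6-methylbenzoyl)-6-methoxyphenyl]methyl}-4-methoxyphenyl)methanone
Conditions: H2 (1 atm), Pd/C (10% palladium metal on carbon), EtOAc/MeOH, rt
Reagents that add atoms: none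
Why: Hydrogenolysis of five aryl benzyl ethers under neutral conditions; the hindered, hydrogen-bonded diaryl ketones and the diarylmethane should survive at ambient pressure and temperature.

## Compound list

1 | 2,4-dihydroxy-6-methylbenzaldehyde | O=Cc1c(C)cc(O)cc1O | starting material
2 | 2,4-bis(benzyloxy)-6-methylbenzaldehyde | O=Cc1c(C)cc(OCc2ccccc2)cc1OCc1ccccc1 | intermediate
3 | 5-methoxyresorcinol | COc1cc(O)cc(O)c1 | starting material
4 | 1-methoxy-3,5-bis(methoxymethoxy)benzene | COCOc1cc(OC)cc(OCOC)c1 | intermediate
5 | [4-methoxy-2,6-bis(methoxymethoxy)phenyl]lithium | [Li]c1c(OCOC)cc(OC)cc1OCOC | intermediate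
6 | [2,4-bis(benzyloxy)-6-methylphenyl][4-methoxy-2,6-bis(methoxymethoxy)phenyl]methanol (racemic) | COCOc1cc(OC)cc(OCOC)c1C(O)c1c(C)cc(OCc2ccccc2)cc1OCc1ccccc1 | intermediate
7 | [2,4-bis(benzyloxy)-6-methylphenyl][4-methoxy-2,6-bis(methoxymethoxy)phenyl]methanone | COCOc1cc(OC)cc(OCOC)c1C(=O)c1c(C)cc(OCc2ccccc2)cc1OCc1ccccc1 | intermediate
8 | [2,4-bis(benzyloxy)-6-methylphenyl](2,6-dihydroxy-4-methoxyphenyl)methanone | COc1cc(O)c(C(=O)c2c(C)cc(OCc3ccccc3)cc2OCc2ccccc2)c(O)c1 | intermediate
9 | [2-(allyloxy)-6-hydroxy-4-methoxyphenyl][2,4-bis(benzyloxy)-6-methylphenyl]methanone | C=CCOc1cc(OC)cc(O)c1C(=O)c1c(C)cc(OCc2ccccc2)cc1OCc1ccccc1 | intermediate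
10 | (3-allyl-2,6-dihydroxy-4-methoxyphenyl)[2,4-bis(benzyloxy)-6-methylphenyl]methanone | C=CCc1c(OC)cc(O)c(C(=O)c2c(C)cc(OCc3ccccc3)cc2OCc2ccccc2)c1O | intermediate
11 | [3-allyl-2,6-bis(benzyloxy)-4-methoxyphenyl][2,4-bis(benzyloxy)-6-methylphenyl]methanone | C=CCc1c(OC)cc(OCc2ccccc2)c(C(=O)c2c(C)cc(OCc3ccccc3)cc2OCc2ccccc2)c1OCc1ccccc1 | intermediate
12 | 9-[3-(ArB)propyl]-9-borabicyclo[3.3.1]nonane | B1(CCCc2c(OC)cc(OCc3ccccc3)c(C(=O)c3c(C)cc(OCc4ccccc4)cc3OCc3ccccc3)c2OCc2ccccc2)C2CCCC1CCC2 | intermediate
13 | [2,6-bis(benzyloxy)-3-(3-hydroxypropyl)-4-methoxyphenyl][2,4-bis(benzyloxy)-6-methylphenyl]methanone | OCCCc1c(OC)cc(OCc2ccccc2)c(C(=O)c2c(C)cc(OCc3ccccc3)cc2OCc2ccccc2)c1OCc1ccccc1 | intermediate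
14 | 3-(ArB)propanal | O=CCCc1c(OC)cc(OCc2ccccc2)c(C(=O)c2c(C)cc(OCc3ccccc3)cc2OCc2ccccc2)c1OCc1ccccc1 | intermediate
15 | 3-(ArB)propanoic acid | OC(=O)CCc1c(OC)cc(OCc2ccccc2)c(C(=O)c2c(C)cc(OCc3ccccc3)cc2OCc2ccccc2)c1OCc1ccccc1 | intermediate
16 | 2-chloro-1,1-dimethoxyethane (chloroacetaldehyde dimethyl acetal) | COC(CCl)OC | starting material
17 | sodium methoxyacetylide | [Na+].[C-]#COC | intermediate
18 | methoxyethyne (methoxyacetylene) | C#COC | intermediate
19 | 3-(ArB)propanoyl chloride | ClC(=O)CCc1c(OC)cc(OCc2ccccc2)c(C(=O)c2c(C)cc(OCc3ccccc3)cc2OCc2ccccc2)c1OCc1ccccc1 | intermediate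
20 | 4-(ArB)but-1-en-1-one (monoalkylketene) | O=C=CCc1c(OC)cc(OCc2ccccc2)c(C(=O)c2c(C)cc(OCc3ccccc3)cc2OCc2ccccc2)c1OCc1ccccc1 | intermediate
21 | 4-[(ArB)methyl]-3-methoxycyclobut-2-en-1-one (racemic) | COC1=CC(=O)C1Cc1c(OC)cc(OCc2ccccc2)c(C(=O)c2c(C)cc(OCc3ccccc3)cc2OCc2ccccc2)c1OCc1ccccc1 | intermediate
22 | acetylene | C#C | starting material
23 | lithium acetylide | [Li]C#C | intermediate
24 | lithium ethynolate | [Li]OC#C | intermediate
25 | (ethynyloxy)tri(propan-2-yl)silane ((triisopropylsilyloxy)acetylene) | C#CO[Si](C(C)C)(C(C)C)C(C)C | intermediate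
26 | (3Z)-5-(ArB)-3-methoxypenta-1,3-dien-1-one (vinylketene, drawn as the isomer expected from outward rotation) | O=C=C/C(OC)=C/Cc1c(OC)cc(OCc2ccccc2)c(C(=O)c2c(C)cc(OCc3ccccc3)cc2OCc2ccccc2)c1OCc1ccccc1 | intermediate
27 | 4-[(1Z)-3-(ArB)-1-methoxyprop-1-en-1-yl]-3-[(triisopropylsilyl)oxy]cyclobut-2-en-1-one (racemic) | O=C1C=C(O[Si](C(C)C)(C(C)C)C(C)C)C1/C(OC)=C/Cc1c(OC)cc(OCc2ccccc2)c(C(=O)c2c(C)cc(OCc3ccccc3)cc2OCc2ccccc2)c1OCc1ccccc1 | intermediate
28 | 7-(ArB)-5-methoxy-3-[(triisopropylsilyl)oxy]hepta-1,3,5-trien-1-one (dienylketene; central double bond cis with respect to the carbon chain, as needed for closure) | O=C=C/C(O[Si](C(C)C)(C(C)C)C(C)C)=C\C(OC)=C\Cc1c(OC)cc(OCc2ccccc2)c(C(=O)c2c(C)cc(OCc3ccccc3)cc2OCc2ccccc2)c1OCc1ccccc1 | intermediate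
29 | 6-[(ArB)methyl]-5-methoxy-3-[(triisopropylsilyl)oxy]cyclohexa-2,4-dien-1-one (racemic) | O=C1C=C(O[Si](C(C)C)(C(C)C)C(C)C)C=C(OC)C1Cc1c(OC)cc(OCc2ccccc2)c(C(=O)c2c(C)cc(OCc3ccccc3)cc2OCc2ccccc2)c1OCc1ccccc1 | intermediate
30 | 2-[(ArB)methyl]-3-methoxy-5-[(triisopropylsilyl)oxy]phenol | Oc1cc(O[Si](C(C)C)(C(C)C)C(C)C)cc(OC)c1Cc1c(OC)cc(OCc2ccccc2)c(C(=O)c2c(C)cc(OCc3ccccc3)cc2OCc2ccccc2)c1OCc1ccccc1 | intermediate
31 | 2-(hydroxymethyl)-6-[(ArB)methyl]-5-methoxy-3-[(triisopropylsilyl)oxy]phenol | OCc1c(O)c(Cc2c(OC)cc(OCc3ccccc3)c(C(=O)c3c(C)cc(OCc4ccccc4)cc3OCc3ccccc3)c2OCc2ccccc2)c(OC)cc1O[Si](C(C)C)(C(C)C)C(C)C | intermediate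
32 | 3-[(ArB)methyl]-2-hydroxy-4-methoxy-6-[(triisopropylsilyl)oxy]benzaldehyde | O=Cc1c(O)c(Cc2c(OC)cc(OCc3ccccc3)c(C(=O)c3c(C)cc(OCc4ccccc4)cc3OCc3ccccc3)c2OCc2ccccc2)c(OC)cc1O[Si](C(C)C)(C(C)C)C(C)C | intermediate
33 | methyl 2,4-dihydroxy-6-methylbenzoate (methyl orsellinate) | COC(=O)c1c(C)cc(O)cc1O | starting material
34 | methyl 4-(benzyloxy)-2-hydroxy-6-methylbenzoate | COC(=O)c1c(C)cc(OCc2ccccc2)cc1O | intermediate
35 | methyl 4-(benzyloxy)-2-methoxy-6-methylbenzoate | COC(=O)c1c(C)cc(OCc2ccccc2)cc1OC | intermediate
36 | 4-(benzyloxy)-2-methoxy-6-methylbenzoic acid | OC(=O)c1c(C)cc(OCc2ccccc2)cc1OC | intermediate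
37 | 5-(benzyloxy)-2-iodo-1-methoxy-3-methylbenzene | COc1cc(OCc2ccccc2)cc(C)c1I | intermediate
38 | [4-(benzyloxy)-2-methoxy-6-methylphenyl]magnesium chloride (LiCl complex) | COc1cc(OCc2ccccc2)cc(C)c1[Mg]Cl | intermediate
39 | 2-{[4-(benzyloxy)-2-methoxy-6-methylphenyl](hydroxy)methyl}-6-[(ArB)methyl]-5-methoxy-3-[(triisopropylsilyl)oxy]phenol (racemic) | OC(c1c(C)cc(OCc2ccccc2)cc1OC)c1c(O)c(Cc2c(OC)cc(OCc3ccccc3)c(C(=O)c3c(C)cc(OCc4ccccc4)cc3OCc3ccccc3)c2OCc2ccccc2)c(OC)cc1O[Si](C(C)C)(C(C)C)C(C)C | intermediate
40 | [4-(benzyloxy)-2-methoxy-6-methylphenyl]{3-[(ArB)methyl]-2-hydroxy-4-methoxy-6-[(triisopropylsilyl)oxy]phenyl}methanone | O=C(c1c(C)cc(OCc2ccccc2)cc1OC)c1c(O)c(Cc2c(OC)cc(OCc3ccccc3)c(C(=O)c3c(C)cc(OCc4ccccc4)cc3OCc3ccccc3)c2OCc2ccccc2)c(OC)cc1O[Si](C(C)C)(C(C)C)C(C)C | intermediate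
41 | [4-(benzyloxy)-2-methoxy-6-methylphenyl]{3-[(ArB)methyl]-2,6-dihydroxy-4-methoxyphenyl}methanone | O=C(c1c(C)cc(OCc2ccccc2)cc1OC)c1c(O)c(Cc2c(OC)cc(OCc3ccccc3)c(C(=O)c3c(C)cc(OCc4ccccc4)cc3OCc3ccccc3)c2OCc2ccccc2)c(OC)cc1O | intermediate
42 | (2,4-dihydroxy-6-methylphenyl)(2,6-dihydroxy-3-{[2,4-dihydroxy-3-(4-hydroxy-2-methoxy-6-methylbenzoyl)-6-methoxyphenyl]methyl}-4-methoxyphenyl)methanone | COc1cc(O)c(C(=O)c2c(C)cc(O)cc2O)c(O)c1Cc1c(OC)cc(O)c(C(=O)c2c(C)cc(O)cc2OC)c1O | target

## Step count and least certain steps

Total: 23 steps. Longest linear sequence: 16 steps, from 5-methoxyresorcinol 3 (steps 2 to 10, 12, 14, 15 and 20 to 23).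

**Step 14 (key step).** The most likely failure is slow ring opening of the donor-substituted cyclobutenone 21 at temperatures the silyl ynol ether tolerates. This would lead to loss of 25 by silyl migration to carbon, or to capture of the vinylketene by the phenol already formed.
Fallback: set out from acid 15 and generate the same vinylketene at room temperature by 1,4-dehydrochlorination. Acid chloride 19 is acylated with the lithium enolate of methyl acetate to give methyl 5-(ArB)-3-oxopentanoate F1. Trimethyl orthoformate and catalytic acid convert it to methyl (2E)-5-(ArB)-3-methoxypent-2-enoate F2. Saponification gives (2E)-5-(ArB)-3-methoxypent-2-enoic acid F3, and oxalyl chloride gives its acid chloride F4. Treatment of F4 with Et3N in the presence of 25 should give vinylketene 26 by γ-deprotonation; cycloaddition and gentle warming then lead through 27 to 29 back to phenol 30.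

**Step 13.** Monolithium acetylide may disproportionate on warming before it is oxidised, and the unhindered parent ynolate may silylate on carbon to give a silylketene instead of the ynol ether.
Fallback: set out from cyclobutenone 21 and use trimethyl({[tri(propan-2-yl)silyl]oxy}ethynyl)silane F5. It is made from commercial trimethylsilylacetylene by the same oxidation and O-silylation, for which a substituted terminal alkyne is the usual substrate. The benzannulation should then give 2-[(ArB)methyl]-3-methoxy-5-[(triisopropylsilyl)oxy]-6-(trimethylsilyl)phenol F6. Protodesilylation of this activated arylsilane with trifluoroacetic acid in CH2Cl2 at 0 °C returns phenol 30.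

**Step 12.** The monoalkylketene may dimerise faster than it is trapped by the volatile alkyne, and the vinylogous ester 21 may hydrolyse on purification.
Fallback: set out from acid 15 (through 19 and 20) and trap the ketene with the more nucleophilic 1,1-dimethoxyethene. This gives 2-[(ArB)methyl]-3,3-dimethoxycyclobutan-1-one F7 (racemic). Loss of methanol on Et3N-deactivated silica or with a trace of acid returns cyclobutenone 21.

**Step 15.** The ortho carbon lies between the phenoxide and the bulky silyl ether, next to a ring that already carries the diarylmethyl group, so the magnesium chelate may fail to deliver formaldehyde.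
Fallback: set out from phenol 30 and use an anionic Fries shift, which also bypasses steps 19 to 21. Amine-catalysed ortho-bromination (NBS, catalytic i-Pr2NH, CH2Cl2, low temperature) should give 2-bromo-6-[(ArB)methyl]-5-methoxy-3-[(triisopropylsilyl)oxy]phenol F8. Its sodium salt (NaH, THF) is acylated with 4-(benzyloxy)-2-methoxy-6-methylbenzoyl chloride F9, made from acid 36 and oxalyl chloride, to give the aryl ester F10. Bromine–lithium exchange with t-BuLi at −95 °C triggers intramolecular transfer of the acyl group from oxygen to the ortho carbon and returns the route at ketone 40.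

**Step 19.** Iodination of the ring C–H positions or simple protodecarboxylation may compete with ipso substitution on this doubly activated ring.
Fallback: set out from acid 36 and replace the carboxyl group by nitrogen first. Curtius rearrangement with diphenylphosphoryl azide and Et3N in tert-butanol passes through 4-(benzyloxy)-2-methoxy-6-methylbenzoyl azide F11 and 5-(benzyloxy)-2-isocyanato-1-methoxy-3-methylbenzene F12 to tert-butyl [4-(benzyloxy)-2-methoxy-6-methylphenyl]carbamate F13. Trifluoroacetic acid releases 4-(benzyloxy)-2-methoxy-6-methylaniline F14. Diazotisation to 4-(benzyloxy)-2-methoxy-6-methylbenzenediazonium chloride F15 and treatment with KI (Sandmeyer-type iodination) return the route at iodide 37.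

## Further compounds

F1 | step 14 | methyl 5-(ArB)-3-oxopentanoate | COC(=O)CC(=O)CCc1c(OC)cc(OCc2ccccc2)c(C(=O)c2c(C)cc(OCc3ccccc3)cc2OCc2ccccc2)c1OCc1ccccc1
F2 | step 14 | methyl (2E)-5-(ArB)-3-methoxypent-2-enoate | COC(=O)/C=C(/OC)CCc1c(OC)cc(OCc2ccccc2)c(C(=O)c2c(C)cc(OCc3ccccc3)cc2OCc2ccccc2)c1OCc1ccccc1
F3 | step 14 | (2E)-5-(ArB)-3-methoxypent-2-enoic acid | OC(=O)/C=C(/OC)CCc1c(OC)cc(OCc2ccccc2)c(C(=O)c2c(C)cc(OCc3ccccc3)cc2OCc2ccccc2)c1OCc1ccccc1
F4 | step 14 | (2E)-5-(ArB)-3-methoxypent-2-enoyl chloride | ClC(=O)/C=C(/OC)CCc1c(OC)cc(OCc2ccccc2)c(C(=O)c2c(C)cc(OCc3ccccc3)cc2OCc2ccccc2)c1OCc1ccccc1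
F5 | step 13 | trimethyl({[tri(propan-2-yl)silyl]oxy}ethynyl)silane | C[Si](C)(C)C#CO[Si](C(C)C)(C(C)C)C(C)C
F6 | step 13 | 2-[(ArB)methyl]-3-methoxy-5-[(triisopropylsilyl)oxy]-6-(trimethylsilyl)phenol | Oc1c([Si](C)(C)C)c(O[Si](C(C)C)(C(C)C)C(C)C)cc(OC)c1Cc1c(OC)cc(OCc2ccccc2)c(C(=O)c2c(C)cc(OCc3ccccc3)cc2OCc2ccccc2)c1OCc1ccccc1
F7 | step 12 | 2-[(ArB)methyl]-3,3-dimethoxycyclobutan-1-one (racemic) | COC1(OC)CC(=O)C1Cc1c(OC)cc(OCc2ccccc2)c(C(=O)c2c(C)cc(OCc3ccccc3)cc2OCc2ccccc2)c1OCc1ccccc1
F8 | step 15 | 2-bromo-6-[(ArB)methyl]-5-methoxy-3-[(triisopropylsilyl)oxy]phenol | Oc1c(Br)c(O[Si](C(C)C)(C(C)C)C(C)C)cc(OC)c1Cc1c(OC)cc(OCc2ccccc2)c(C(=O)c2c(C)cc(OCc3ccccc3)cc2OCc2ccccc2)c1OCc1ccccc1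
F9 | step 15 | 4-(benzyloxy)-2-methoxy-6-methylbenzoyl chloride | COc1cc(OCc2ccccc2)cc(C)c1C(Cl)=O
F10 | step 15 | 2-bromo-6-[(ArB)methyl]-5-methoxy-3-[(triisopropylsilyl)oxy]phenyl 4-(benzyloxy)-2-methoxy-6-methylbenzoate | COc1cc(OCc2ccccc2)cc(C)c1C(=O)Oc1c(Br)c(O[Si](C(C)C)(C(C)C)C(C)C)cc(OC)c1Cc1c(OC)cc(OCc2ccccc2)c(C(=O)c2c(C)cc(OCc3ccccc3)cc2OCc2ccccc2)c1OCc1ccccc1
F11 | step 19 | 4-(benzyloxy)-2-methoxy-6-methylbenzoyl azide | COc1cc(OCc2ccccc2)cc(C)c1C(=O)N=[N+]=[N-]
F12 | step 19 | 5-(benzyloxy)-2-isocyanato-1-methoxy-3-methylbenzene | COc1cc(OCc2ccccc2)cc(C)c1N=C=O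
F13 | step 19 | tert-butyl [4-(benzyloxy)-2-methoxy-6-methylphenyl]carbamate | COc1cc(OCc2ccccc2)cc(C)c1NC(=O)OC(C)(C)C
F14 | step 19 | 4-(benzyloxy)-2-methoxy-6-methylaniline | COc1cc(OCc2ccccc2)cc(C)c1N
F15 | step 19 | 4-(benzyloxy)-2-methoxy-6-methylbenzenediazonium chloride | COc1cc(OCc2ccccc2)cc(C)c1[N+]#N.[Cl-]
A1 | alternative 1 | tert-butyl 2-[5-(benzyloxy)-2-(2,6-bis(benzyloxy)-4-methoxybenzoyl)-3-methoxyphenyl]acetate | CC(C)(C)OC(=O)Cc1cc(OCc2ccccc2)cc(OC)c1C(=O)c1c(OCc2ccccc2)cc(OC)cc1OCc1ccccc1
A2 | alternative 1 | 5-(benzyloxy)-3-methoxy-2-(trimethylsilyl)phenyl trifluoromethanesulfonate | COc1cc(OCc2ccccc2)cc(OS(=O)(=O)C(F)(F)F)c1[Si](C)(C)C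
A3 | alternative 1 | tert-butyl 3-[2,6-bis(benzyloxy)-4-methoxyphenyl]-3-oxopropanoate | CC(C)(C)OC(=O)CC(=O)c1c(OCc2ccccc2)cc(OC)cc1OCc1ccccc1
A4 | alternative 2 | dibenzo[b,e]oxepin-11(6H)-one carrying the whole protected skeleton | COc1cc(OCc2ccccc2)c(C(=O)c2c(C)cc(OCc3ccccc3)cc2OCc2ccccc2)c(OCc2ccccc2)c1Cc1c(OC)cc(OCc3ccccc3)c2c1OCc1cc(OCc3ccccc3)cc(OC)c1C2=O
A5 | alternative 2 | 4-(benzyloxy)-2-methoxy-6-({2-[(ring B/ring A unit)methyl]-5-(benzyloxy)-3-methoxyphenoxy}methyl)benzoic acid (tethered acid) | COc1cc(OCc2ccccc2)c(C(=O)c2c(C)cc(OCc3ccccc3)cc2OCc2ccccc2)c(OCc2ccccc2)c1Cc1c(OC)cc(OCc2ccccc2)cc1OCc1cc(OCc2ccccc2)cc(OC)c1C(=O)O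
A6 | alternative 3 | 4-[2,6-bis(benzyloxy)-4-methoxybenzoyl]-5-methylcyclohexane-1,3-dione (racemic, relative configuration not fixed; both centres are lost on aromatisation) | CC1CC(=O)CC(=O)C1C(=O)c1c(OCc2ccccc2)cc(OC)cc1OCc1ccccc1
A7 | alternative 3 | 1-[2,6-bis(benzyloxy)-4-methoxyphenyl]butane-1,3-dione | CC(=O)CC(=O)c1c(OCc2ccccc2)cc(OC)cc1OCc1ccccc1
A8 | alternative 3 | ethyl (2E)-but-2-enoate (ethyl crotonate) | C/C=C/C(=O)OCC
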